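| setting | spring | dusk | summer | flask |
|---|---|---|---|---|
| first end groups | 0.11 M | 0.11 M | 0.17 M | 0.11 M |
| second end groups | 0.16 M | 0.25 M | 0.112 M | 0.112 M |
| remark | run made earlier | run made earlier | run made earlier |  |
| time |  |  |  | 20 h |

- spring (time / h: links / %, first end groups / %): 2.00: 39.7, 60.4; 3.00: 50.5, 49.3; 5.00: 61.6, 37.7; 8.00: 71.3, 26.5; 15.0: 81.4, 17.5; 25.0: 88.6, 9.1
- dusk (time / h: links / %, first end groups / %): 2.00: 56.7, 42.1; 3.00: 68.9, 30.3; 5.00: 80.2, 19.0; 8.00: 89.0, 11.2; 15.0: 94.0, 3.8; 25.0: 99.4, 1.1
- summer (time / h: links / %, first end groups / %): 2.00: 28.7, 71.8; 4.00: 38.8, 59.6; 6.00: 43.3, 54.1; 12.0: 49.3, 47.9; 25.0: 57.1, 43.8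

(standard deviation of a reading: 1 percentage point)

- what may be going on: first end groups + second end groups -> links + released group; second end groups <-> dormant form

1. concentration of links at 20 h, in M
2. concentration of first end groups at 20 h, in M

One second-order rate constant cannot carry the spring run: its readings give an apparent 1.86 M⁻¹ h⁻¹ up to 2.00 h, but 1.02 M⁻¹ h⁻¹ between 15.0 h and 25.0 h.

So what can you carry to another flask? Write A for first end groups and P for second end groups not yet linked, free or dormant. Take P/A, divide it by its starting value, take the logarithm, and divide by the charged excess of P. This clock, G, stands in the spring run at 18.1 M⁻¹ at 15.0 h and 28.3 M⁻¹ at 25.0 h. Interpolated to 20 h, it is 23.2 M⁻¹, the apparent rate constant summed over time.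

What does that leave in the flask? Its charges differ by 0.00200 M, so G shrinks to 1/A minus one over the charge, the integrated second-order rate law. On the spring clock, your reckoning gives A = 0.0310 M and links 0.0790 M.

The forecast, from “A quasi-steady integration then gives” its value, says 0.074 M of links and 0.036 M of first end groups, more of the latter than your reckoning.

The flask gives 0.0769 M of links and 0.0331 M of first end groups.

    first end groups + second end groups → links + released group (k = 2.10 M⁻¹ h⁻¹)
    second end groups ⇌ dormant form (K = 2.00, k = 0.0760 h⁻¹)

The flask's own clock is 21.1 M⁻¹, below the spring value. Its second end groups have a linking half-life of 4.6 h at 2.53 h and 10 h at 20.0 h, twice as long. For the neighbour flask charged with 0.28 M of second end groups, the spring clock gives 0.00130 M of first end groups, and that flask holds 0.00118 M.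

Readings and results are simulated from invented constants; the scatter is artificial.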